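**Assumption:** Robustol has no stereocentres, and its 22-membered ring is too flexible for stable planar chirality. It is therefore achiral, and the "single enantiomer" requirement has nothing to act on.

## Retrosynthetic overview
1. Robustol (8) comes from global O-demethylation of robustol trimethyl ether (7).
2. Key step: cut both aryl–CH2 bonds of 7 at once, giving dibromo diaryl ether 3 and the C14 bis-borane 6. This is a two-component double B-alkyl Suzuki "stapling", chosen instead of the usual macro-Ullmann or RCM/hydrogenation closure.
3. Bis-borane 6 comes from commercial tetradeca-1,13-diene (4) and 9-BBN (5), so the whole tether is bought in one piece.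
4. Diaryl ether 3 comes from a Chan–Lam C–O coupling of bromophenol 1 with bromoarylboronic acid 2, leaving both C–Br bonds intact.
5. Ring order: both benzene rings are purchased, and the only ring formed is the 22-membered macrocycle in step 3.

## Route

**Step 1**
Reactants: 1, 4-bromo-2,6-dimethoxyphenol; 2, (3-bromo-5-methoxyphenyl)boronic acid (2 equiv)
Product: 3, 5-bromo-2-(3-bromo-5-methoxyphenoxy)-1,3-dimethoxybenzene
Conditions: Cu(OAc)2 (1 equiv), pyridine (5 equiv), 4 Å MS, CH2Cl2, dry air, rt, 36 h
Reagents that add atoms: none (all product atoms come from 1 and 2)
Why: Chan–Evans–Lam oxidative C–O coupling runs at room temperature through Cu(II)/Cu(III), tolerates di-ortho-substituted phenols, leaves both aryl bromides untouched, and the para-bromine blocks oxidative dimerisation of the syringol-type phenol; no stereocentre is formed.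

**Step 2**
Reactants: 4, tetradeca-1,13-diene; 5, 9-borabicyclo[3.3.1]nonane (9-BBN-H, 2.0 equiv)
Product: 6, 1,14-bis(9-borabicyclo[3.3.1]nonan-9-yl)tetradecane (not isolated, used as a THF solution)
Conditions: 9-BBN-H (0.5 M in THF), THF, 0 °C → rt, 6 h, Ar
Reagents that add atoms: 9-BBN-H (compound 5), B1C2CCCC1CCC2
Why: Anti-Markovnikov hydroboration of both terminal alkenes by 9-BBN is more than 99% terminal-selective, giving a linear (CH2)14 unit with boron at each end; no stereocentre is formed.

**Step 3 (key step)**
Reactants: 3, dibromo diaryl ether; 6, bis-borane (1:1)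
Product: 7, robustol tri-O-methyl ether. It is a 22-membered oxa-[meta,para]cyclophane in which a (CH2)14 chain links C3 of the 5-methoxyphenoxy ring to C4 of the 2,6-dimethoxyphenyl ring.
Conditions: PdCl2(dppf)·CH2Cl2 (15 mol %), AsPh3 (15 mol %), Cs2CO3 (6 equiv), degassed DMF/THF/H2O, 60 °C; 3 and 6 premixed in one THF solution and added by syringe pump over 20 h (final ≈ 2 mM); NaBO3 work-up to remove borane residues
Reagents that add atoms: none
Why: This is a double B-alkyl Suzuki–Miyaura cross-coupling, a known reaction class for making cyclophanes from α,ω-bis(9-BBN)alkanes and dihaloarenes, in which the first coupling tethers the symmetric chain to either ring (so both orders converge on 7), pseudo-high dilution makes the second coupling an intramolecular closure of a strain-free ring, and dppf suppresses β-hydride elimination; no stereocentre is formed.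

**Step 4**
Reactants: 7, robustol tri-O-methyl ether
Product: 8, robustol
Conditions: BBr3 (9 equiv), CH2Cl2, −78 °C → rt, 12 h, Ar; then MeOH/H2O, 0 °C
Reagents that add atoms: none (each CH3 is replaced by H from the work-up)
Why: Lewis-acid aryl methyl ether cleavage by BBr3 removes only the three O–CH3 groups, because a diaryl ether oxygen has no sp3 carbon for bromide to attack and the saturated tether is inert; no stereocentre is involved.

## Compound list
1 | 4-bromo-2,6-dimethoxyphenol | COc1cc(Br)cc(OC)c1O | starting material
2 | (3-bromo-5-methoxyphenyl)boronic acid | COc1cc(Br)cc(c1)B(O)O | starting material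
3 | 5-bromo-2-(3-bromo-5-methoxyphenoxy)-1,3-dimethoxybenzene | COc1cc(Br)cc(Oc2c(OC)cc(Br)cc2OC)c1 | intermediate
4 | tetradeca-1,13-diene | C=CCCCCCCCCCCCC=C | starting material
5 | 9-borabicyclo[3.3.1]nonane (9-BBN-H) | B1C2CCCC1CCC2 | starting material
6 | 1,14-bis(9-borabicyclo[3.3.1]nonan-9-yl)tetradecane | C(CCCCCCCCCCCCCB1C2CCCC1CCC2)B1C2CCCC1CCC2 | intermediate
7 | robustol tri-O-methyl ether | COc1cc2cc(c1)Oc1c(OC)cc(cc1OC)CCCCCCCCCCCCCC2 | intermediate
8 | robustol (achiral) | Oc1cc2cc(c1)Oc1c(O)cc(cc1O)CCCCCCCCCCCCCC2 | target

## Summary
Total step count: 4.
Longest linear sequence: 3 (step 1 or 2 → step 3 → step 4).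

**Steps most likely to fail, with fallbacks**
1. **Step 3, two-component macrocyclisation.** The risks are linear oligomers, the [2+2] dimer and hydrodebromination.
   - Fallback: close the ring at a different bond in a unimolecular step.
   - Couple 3 twice with oct-7-enylzinc bromide (from 8-bromo-1-octene, Negishi) to give the bis(oct-7-enyl) diaryl ether.
   - Carry out RCM at 1 mM (8 + 8 − 2 = 14 carbons), then H2, Pd/C, which gives the same 7.
2. **Step 1, Chan–Lam coupling on a hindered, oxidisable phenol with an electron-poor boronic acid.** The risks are low conversion and phenol oxidation.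
   - Fallback: use metal-free, oxidant-free O-arylation.
   - Treat the potassium phenoxide of 1 with (3-bromo-5-methoxyphenyl)(2,4,6-trimethoxyphenyl)iodonium tosylate, made from 1-bromo-3-iodo-5-methoxybenzene.
   - The ether forms by ligand coupling at I(III), which tolerates di-ortho substitution.
3. **Step 4, triple demethylation.** The risks are incomplete cleavage of the flanking OMe groups and air oxidation of the electron-rich product.
   - Fallback: change the protecting-group strategy.
   - Run the route in the tri-O-benzyl series, using 2,6-bis(benzyloxy)-4-bromophenol and (3-benzyloxy-5-bromophenyl)boronic acid.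
   - Finish with neutral hydrogenolysis (H2, Pd/C).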